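- If you add the mono adduct and solid substrate columns of a run, they fall short of the whole charge, and that gap tells you how to read these flasks.

the same everywhere: gas 60 mM (held)

| flask | solid substrate | temperature | remark | time |
|---|---|---|---|---|
| Saturday's | 0.12 M | 0 °C | run made earlier |  |
| Tuesday's | 0.38 M | 40 °C | run made earlier |  |
| south-west | 0.10 M | 75 °C |  | 5.0 min |
| north | 0.10 M | 55 °C |  | 5.0 min |
| north-west | 0.30 M | 5 °C |  | 5.0 min |
| south-east | 0.20 M | 35 °C |  | 5.0 min |

| run | time / min | mono adduct / % | solid substrate / % |
|---|---|---|---|
| Saturday's | 4.00 | 0 | 85.2 |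
| Saturday's | 8.00 | 1.7 | 82.4 |
| Saturday's | 12.0 | 4.7 | 81.4 |
| Saturday's | 15.0 | 5.4 | 79.8 |
| Saturday's | 25.0 | 9.9 | 76.1 |
| Saturday's | 30.0 | 11.3 | 74.3 |
| Tuesday's | 0.417 | 0 | 98.4 |
| Tuesday's | 0.667 | 0.1 | 96.5 |
| Tuesday's | 1.00 | 0.1 | 95.8 |
| Tuesday's | 1.33 | 0 | 95.2 |
| Tuesday's | 2.00 | 0.8 | 95.0 |
| Tuesday's | 3.00 | 1.7 | 93.3 |
| Tuesday's | 5.00 | 4.7 | 91.1 |

(scatter of a reading: 0.5 percentage points)

1. the flasks by amount of mono adduct, in percent of the solid substrate charged, highest first, at 5.0 min (south-west / north / north-west / south-east)
2. the amount of mono adduct, in percent of the solid substrate charged of the flask you put first, at 5.0 min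
3. the amount of mono adduct, in percent of the solid substrate charged of the flask you put last, at 5.0 min

- Here is the puzzle. Cold Saturday's run lacks 14.4% of its charge at its last reading, while warmer Tuesday's run lacks 4.20%, which is less.
- Now reckon in concentration. Saturday's gap is 17.3 mM and Tuesday's is 16.0 mM, equal within the scatter.
- I read their mean, 16.6 mM, as the dissolved pool: the solid substrate that has left the solid but has not become mono adduct.
- Follow one molecule: my reading is that it passes through this pool before it can react. While solid is left, I take a flask to work from the pool, not from the charge, so I take its rate as zero order in the charge.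
- My rule: at a fixed temperature and time, and while solid is left, the mono adduct made in mM stays the same, so the percent yield goes as one over the charge.
- Tuesday's last reading gives 17.9 mM of mono adduct by 5.00 min. South-east is cooler at 35 °C, so over its charge of 0.20 M I expect somewhat under 8.95% there.
- I expect hot, thin flasks first. The south-west figure needs a rate at 75 °C, above the 40 °C of Tuesday's run, so my figure for it is shaky.
- The forecast gives south-west > north > south-east > north-west, with 95% on top and 0.3% last. It calls the south-west charge “nearly consumed”.
- The simulation gives south-west > north > south-east > north-west, with 43.3% on top and 0.695% last.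

    starting material + coupling partner → mono adduct + by-product (k = 5.20 M⁻¹ min⁻¹, Ea = 48.0 kJ mol⁻¹)
    starting material + coupling partner → other mono adduct + by-product (k = 0.260 M⁻¹ min⁻¹, Ea = 56.0 kJ mol⁻¹)
    coupling partner + mono adduct → bis adduct + by-product (k = 0.150 M⁻¹ min⁻¹, Ea = 68.0 kJ mol⁻¹)
    coupling partner + other mono adduct → bis adduct + by-product (k = 23.0 M⁻¹ min⁻¹, Ea = 59.0 kJ mol⁻¹)
    gas ⇌ coupling partner, rate k5*(csat - [coupling partner]) (kL = 0.440 min⁻¹)
    solid substrate ⇌ starting material, rate k6*(cs6 - [starting material]) while solid is left; crystals form when [starting material] > cs6 (solubility = 18.0 mM, k = 1.90 min⁻¹)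
    coupling partner → decomposition product (k = 1.00 × 10⁻⁴ min⁻¹, Ea = 117 kJ mol⁻¹)
    (constants at 35 °C)

- The order holds, but the top does not: south-west still has 34.6% of its charge as solid at 5.00 min. Its starting material, the dissolved pool, stands at 11.4 mM, below the 16.6 mM read from the runs.
- Take one more flask like south-west, but with 0.40 M of solid substrate. The same 43.3 mM of mono adduct over that charge gives 10.8%. That flask gives 10.8%, with 11.4 mM of starting material in solution.

Readings and results were computed for an exercise, noise included.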